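**Remarks on the chemistry.** Locants C1–C15 are the germacranolide numbers of the target: C1 ketone, C2=C3 furanone olefin, C4 bearing C15H2OH, C6 lactone O–CH, C7 ring-fusion CH, C8 crotonate CH, C10 quaternary carbon bearing C14H3, C11=C13 exocyclic methylene, C12 lactone carbonyl. By CIP analysis the target is 6S,7S,8R,10R with a Z C4=C5 bond. Amine adducts 19–23 are drawn as the 11S epimer (aminomethyl trans to the C7 chain); the epimer would serve equally, because C11 becomes planar again in step 15.

## Retrosynthetic overview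

1. The ring O–C10–C1(=O)–C2=C3 is a 3(2H)-furanone, the cyclodehydrated form of the hydroxy ynone C10(O)–C1≡C2–C3(=O)–C4. C3 carries only O, C2 and C4, so it can be supplied as CO between a C4 vinyl iodide and the C2 terminus of an alkyne; this is the feature that makes the key step possible.
2. Key disconnection C2–C3 (with C3–C4): an intramolecular carbonylative Sonogashira coupling of acyclic 19 closes the ten-membered carbocycle. Amine addition and acid in the same flask close the furanone transannularly (O10→C3).
3. C7–C8: an indium Barbier union of bromomethyl butenolide 10 (C4–C7, C11–C13, C15) with ynal 16 (C1, C2, C8–C10, C14) sets C7 and C8 from C6 and creates the α-methylene lactone. The methylene is masked as its dimethylamine adduct across the palladium step.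
4. Fragment 10: propargyl silyl ether + acrolein, Sharpless kinetic resolution (C6), directed hydroalumination–iodination (Z C4=C5), esterification and ring-closing metathesis. Fragment 16: (S)-2-methylglycidol (C10).
5. Ring order: butenolide (lactone) ring, then the ten-membered carbocycle, then the furanone ring; last, release of C11=C13 and of the C15 hydroxyl.

Key step: step 14

## Route

Step 1
Reactants: 1 tert-butyl(diphenyl)(prop-2-yn-1-yloxy)silane; 2 acrolein
Product: 4 rac-6-[(tert-butyldiphenylsilyl)oxy]hex-1-en-4-yn-3-ol, via lithium acetylide 3 (not isolated)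
Conditions: n-BuLi, THF, −78 °C; then 2, −78 °C; aq. NH4Cl
Reagents that add atoms: none
Why: Lithium acetylide 1,2-addition to the enal carbonyl (acetylide addition; at −78 °C it outruns conjugate addition); the C6 carbinol forms racemic and is resolved in step 2.

Step 2
Reactants: 4 rac-6-[(tert-butyldiphenylsilyl)oxy]hex-1-en-4-yn-3-ol
Product: 5 (3R)-6-[(tert-butyldiphenylsilyl)oxy]hex-1-en-4-yn-3-ol
Conditions: Ti(OiPr)4 (0.15 equiv), D-(−)-diisopropyl tartrate (0.2 equiv), t-BuOOH (0.6 equiv), 4 Å sieves, CH2Cl2, −20 °C, stopped just past half conversion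
Reagents that add atoms: none
Why: Sharpless kinetic resolution: with the D-(−)-tartrate titanium catalyst the (S)-alcohol is the fast-reacting enantiomer and is epoxidized at its vinyl group, so unreacted (R)-5 (the C6 configuration of the target) is recovered; alkyne and silyl ether are inert.

Step 3
Reactants: 5 (3R)-6-[(tert-butyldiphenylsilyl)oxy]hex-1-en-4-yn-3-ol
Product: 7 (3R,4Z)-6-[(tert-butyldiphenylsilyl)oxy]-5-iodohexa-1,4-dien-3-ol, via cyclic vinylaluminate 6 (not isolated)
Conditions: NaAlH2(OCH2CH2OMe)2 (Red-Al), THF, 0 °C; then I2, −78 → 0 °C; aq. potassium sodium tartrate, Na2S2O3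
Reagents that add atoms: iodine, II
Why: Hydroxyl-directed trans-hydroalumination of a propargylic alcohol followed by iodinolysis: hydride goes to C5 and aluminium to C4 within a five-membered oxa-aluminacycle, and iodine replaces aluminium with retention, which fixes the Z C4=C5 geometry (iodine cis to C6) and leaves C6 untouched.

Step 4
Reactants: 7 (3R,4Z)-6-[(tert-butyldiphenylsilyl)oxy]-5-iodohexa-1,4-dien-3-ol; 8 2-(bromomethyl)prop-2-enoic acid
Product: 9 (3R,4Z)-6-[(tert-butyldiphenylsilyl)oxy]-5-iodohexa-1,4-dien-3-yl 2-(bromomethyl)prop-2-enoate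
Conditions: N,N'-diisopropylcarbodiimide, DMAP (5 mol %), CH2Cl2, 0 °C
Reagents that add atoms: none
Why: Steglich esterification of the secondary alcohol, with little DMAP so that the allylic bromide is not displaced; the C6–O bond is not broken, so configuration is retained.

Step 5
Reactants: 9 (3R,4Z)-6-[(tert-butyldiphenylsilyl)oxy]-5-iodohexa-1,4-dien-3-yl 2-(bromomethyl)prop-2-enoate
Product: 10 (5R)-3-(bromomethyl)-5-[(1Z)-3-[(tert-butyldiphenylsilyl)oxy]-2-iodoprop-1-en-1-yl]furan-2(5H)-one
Conditions: second-generation Grubbs catalyst RuCl2(=CHPh)(H2IMes)(PCy3) (5 mol %), CH2Cl2, 40 °C, 5 mM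
Reagents that add atoms: none
Why: Ring-closing metathesis between the terminal vinyl group and the 2-substituted acrylate closes the butenolide (C7=C11) with loss of ethene; the trisubstituted iodoalkene does not engage and C6 is untouched.

Step 6
Reactants: 11 (S)-2-methylglycidol
Product: 12 (2R)-2-methylpent-4-ene-1,2-diol
Conditions: CH2=CHMgBr (2.5 equiv), CuI (10 mol %), THF, −30 → 0 °C; aq. NH4Cl
Reagents that add atoms: vinylmagnesium bromide, C=C[Mg]Br
Why: Copper-catalysed Grignard opening of the epoxide by SN2 attack at the unsubstituted CH2 (future C9); the quaternary center C10 is not a reaction site, so the purchased configuration is carried over (the descriptor changes only through CIP priorities).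

Step 7
Reactants: 12 (2R)-2-methylpent-4-ene-1,2-diol
Product: 13 (2R)-2-methyl-1,2-bis[(triethylsilyl)oxy]pent-4-ene
Conditions: Et3SiOTf (2.4 equiv), 2,6-lutidine, CH2Cl2, −78 → 0 °C
Reagents that add atoms: triethylsilyl trifluoromethanesulfonate, CC[Si](CC)(CC)OS(=O)(=O)C(F)(F)F
Why: Silyl ether formation with the silyl triflate, which is reactive enough to cap the tertiary hydroxyl as well as the primary one.

Step 8
Reactants: 13 (2R)-2-methyl-1,2-bis[(triethylsilyl)oxy]pent-4-ene
Product: 14 (2R)-2-methyl-2-[(triethylsilyl)oxy]pent-4-enal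
Conditions: (COCl)2, DMSO, CH2Cl2, −78 → −30 °C; then Et3N, −78 → 0 °C
Reagents that add atoms: none
Why: Swern oxidation run directly on the bis-silyl ether: the chlorosulfonium reagent cleaves and oxidizes the unhindered primary triethylsilyl ether while the tertiary one survives, and the aldehyde has no α-hydrogen, so C10 cannot epimerize.

Step 9
Reactants: 14 (2R)-2-methyl-2-[(triethylsilyl)oxy]pent-4-enal
Product: 15 (3R)-3-methyl-3-[(triethylsilyl)oxy]hex-5-en-1-yne
Conditions: dimethyl (1-diazo-2-oxopropyl)phosphonate, K2CO3, MeOH, 0 → 25 °C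
Reagents that add atoms: dimethyl (1-diazo-2-oxopropyl)phosphonate, COP(=O)(OC)C(=[N+]=[N-])C(C)=O
Why: Seyferth–Gilbert homologation in the Ohira–Bestmann form converts the aldehyde into the terminal alkyne (C1≡C2) under carbonate conditions that leave the tertiary silyl ether and the quaternary center intact.

Step 10
Reactants: 15 (3R)-3-methyl-3-[(triethylsilyl)oxy]hex-5-en-1-yne
Product: 16 (3R)-3-methyl-3-[(triethylsilyl)oxy]pent-4-ynal
Conditions: O3, pyridine (3 equiv), CH2Cl2, −78 °C, stopped at the alkene end point (indicator dye)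
Reagents that add atoms: ozone, [O-][O+]=O
Why: Ozonolysis, which cleaves the terminal alkene far faster than the terminal alkyne when stopped at the alkene end point; pyridine converts the carbonyl oxide directly into the aldehyde.

Step 11
Reactants: 10 (5R)-3-(bromomethyl)-5-[(1Z)-3-[(tert-butyldiphenylsilyl)oxy]-2-iodoprop-1-en-1-yl]furan-2(5H)-one; 16 (3R)-3-methyl-3-[(triethylsilyl)oxy]pent-4-ynal
Product: 17 (4S,5R)-5-[(1Z)-3-[(tert-butyldiphenylsilyl)oxy]-2-iodoprop-1-en-1-yl]-4-[(1R,3R)-1-hydroxy-3-methyl-3-[(triethylsilyl)oxy]pent-4-yn-1-yl]-3-methylideneoxolan-2-one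
Conditions: In powder (1.5 equiv), THF/H2O (3:1), 25 °C
Reagents that add atoms: none
Why: Barbier allylation: the allylindium from 10 reacts at its γ-carbon C7 through a closed six-membered transition state on the face opposite the C6 substituent (trans-lactone, C7), with the aldehyde residue equatorial and ring carbon C6 in the place of an E γ-substituent (C8), and the allylic shift creates the exocyclic C11=C13 methylene.

Step 12
Reactants: 17 Barbier adduct with free 8-OH
Product: 18 8-O-[(E)-but-2-enoyl] ester of 17 (6R,7S,8R,10R)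
Conditions: (E)-but-2-enoic anhydride, DMAP (0.2 equiv), Et3N, CH2Cl2, 0 °C
Reagents that add atoms: (E)-but-2-enoic anhydride, C/C=C/C(=O)OC(=O)/C=C/C
Why: DMAP-catalysed acylation of the only free hydroxyl with the anhydride, with retention at C8 and of the E-olefin; prompt acylation also blocks migration of the lactone to O8.

Step 13
Reactants: 18 crotonate with free α-methylene lactone
Product: 19 13-(dimethylamino)-11,13-dihydro adduct of 18 (6R,7S,8R,10R,11S)
Conditions: Me2NH (2 M in THF, 1.5 equiv), THF, 0 °C
Reagents that add atoms: dimethylamine, CNC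
Why: Aza-Michael addition of a secondary amine to the α-methylene-γ-butyrolactone, much faster than addition to the β-substituted crotonate; protonation gives the 11S adduct, and the C11=C13 alkene, which could intercept organopalladium species in step 14, stays masked until step 15.

Step 14
Reactants: 19 amine-masked vinyl iodide/terminal alkyne
Product: 22 15-O-TBDPS-13-(dimethylamino)-11,13-dihydro derivative of the target (6S,7S,8R,10R,11S), via macrocyclic ynone 20 (not isolated), via enaminone 21 (not isolated)
Conditions: PdCl2(PPh3)2 (10 mol %), CuI (10 mol %), CO (1 atm), Et3N, THF, 40 °C, slow addition of 19 (final 2 mM); then Me2NH (2 M in THF), 25 °C; then 2 M aq. HCl, 25 °C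
Reagents that add atoms: carbon monoxide, [C-]#[O+]; water, O
Why: Proposed new method: zerovalent palladium inserts into the C4–I bond with retention, CO insertion gives the C3 acylpalladium, the copper acetylide of C2 transmetalates and reductive elimination forms C2–C3 to give the strained ten-membered ynone 20; dimethylamine then adds to C1 (21), and aqueous acid cleaves the C10 silyl ether, hydrolyses the enaminone and cyclodehydrates the hydroxy-1,3-diketone to the 3(2H)-furanone. The closest known reaction types are the intermolecular carbonylative Sonogashira coupling of vinyl iodides (including its one-flask extension to 3(2H)-furanones with tertiary propargylic alcohols), the carbonylative Stille macrocyclization and the amine/acid conversion of 4-hydroxyalk-2-ynones into 3(2H)-furanones; their combination in a medium-ring closure is what is new. The ten-membered carbocycle closes by reductive elimination from an eleven-membered acyl(alkynyl)palladium metallacycle, and the furanone closes by transannular 5-exo-trig attack of the C10 oxygen on the C3 carbonyl followed by loss of water, the only mode open to that oxygen. No stereocenter is formed: C6, C7, C8 and C10 are spectators, the C4=C5 geometry is retained through oxidative addition and CO insertion, and the C10 configuration fixes the face of the oxygen bridge. The step needs carbonylative over direct coupling and ring closure over oligomerization: direct coupling would give a strained nine-membered cis-enyne, slow addition keeps the acylpalladium dilute, the Z olefin and the trans-lactone turn the two chain ends towards each other, and the amine mask at C11/C13 and the silyl ethers at O10 and O15 remove the alkene and hydroxyl groups that could trap vinyl- or acylpalladium.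

Step 15
Reactants: 22 amine-masked silyl-protected bicycle
Product: 24 15-O-(tert-butyldiphenylsilyl) ether of the target (6S,7S,8R,10R), via ammonium iodide 23 (not isolated)
Conditions: MeI, THF, 25 °C; then NaHCO3, H2O/CH2Cl2, 25 °C
Reagents that add atoms: none
Why: Exhaustive methylation and E1cB (Hofmann-type) elimination of the β-ammonium lactone under bicarbonate regenerates the C11=C13 methylene and removes the temporary C11 stereocenter.

Step 16
Reactants: 24 15-O-(tert-butyldiphenylsilyl) ether of the target
Product: 25 CNP0225232.1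
Conditions: HF·pyridine, pyridine/THF, 0 → 25 °C
Reagents that add atoms: none
Why: Fluoride-mediated silyl ether cleavage with buffered HF·pyridine, which the enoates, the furanone and the lactone tolerate, releases the C15 hydroxyl.

## Compound list

1 | tert-butyl(diphenyl)(prop-2-yn-1-yloxy)silane | C#CCO[Si](c1ccccc1)(c1ccccc1)C(C)(C)C | starting material
2 | acrolein (prop-2-enal) | C=CC=O | starting material
3 | lithium acetylide of 1 | [Li]C#CCO[Si](c1ccccc1)(c1ccccc1)C(C)(C)C | intermediate
4 | rac-6-[(tert-butyldiphenylsilyl)oxy]hex-1-en-4-yn-3-ol | C=CC(O)C#CCO[Si](c1ccccc1)(c1ccccc1)C(C)(C)C | intermediate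
5 | (3R)-6-[(tert-butyldiphenylsilyl)oxy]hex-1-en-4-yn-3-ol | C=C[C@@H](O)C#CCO[Si](c1ccccc1)(c1ccccc1)C(C)(C)C | intermediate
6 | sodium alkoxy(vinyl)aluminate from 5 (five-membered oxa-aluminacycle, Al on C4, two 2-methoxyethoxy ligands) | [Na+].COCCO[Al-]1(OCCOC)O[C@H](C=C)C=C1CO[Si](c2ccccc2)(c2ccccc2)C(C)(C)C | intermediate
7 | (3R,4Z)-6-[(tert-butyldiphenylsilyl)oxy]-5-iodohexa-1,4-dien-3-ol | C=C[C@@H](O)/C=C(/CO[Si](c1ccccc1)(c1ccccc1)C(C)(C)C)I | intermediate
8 | 2-(bromomethyl)prop-2-enoic acid | C=C(CBr)C(=O)O | starting material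
9 | (3R,4Z)-6-[(tert-butyldiphenylsilyl)oxy]-5-iodohexa-1,4-dien-3-yl 2-(bromomethyl)prop-2-enoate | C=C(CBr)C(=O)O[C@H](C=C)/C=C(/CO[Si](c1ccccc1)(c1ccccc1)C(C)(C)C)I | intermediate
10 | (5R)-3-(bromomethyl)-5-[(1Z)-3-[(tert-butyldiphenylsilyl)oxy]-2-iodoprop-1-en-1-yl]furan-2(5H)-one | O=C1O[C@@H](/C=C(/CO[Si](c2ccccc2)(c2ccccc2)C(C)(C)C)I)C=C1CBr | intermediate
11 | (S)-2-methylglycidol, [(2S)-2-methyloxiran-2-yl]methanol | OC[C@@]1(C)CO1 | starting material
12 | (2R)-2-methylpent-4-ene-1,2-diol | C=CC[C@@](C)(O)CO | intermediate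
13 | (2R)-2-methyl-1,2-bis[(triethylsilyl)oxy]pent-4-ene | C=CC[C@](C)(CO[Si](CC)(CC)CC)O[Si](CC)(CC)CC | intermediate
14 | (2R)-2-methyl-2-[(triethylsilyl)oxy]pent-4-enal | C=CC[C@](C)(C=O)O[Si](CC)(CC)CC | intermediate
15 | (3R)-3-methyl-3-[(triethylsilyl)oxy]hex-5-en-1-yne | C=CC[C@](C)(C#C)O[Si](CC)(CC)CC | intermediate
16 | (3R)-3-methyl-3-[(triethylsilyl)oxy]pent-4-ynal | O=CC[C@](C)(C#C)O[Si](CC)(CC)CC | intermediate
17 | Barbier adduct, trans-α-methylene lactone with free 8-OH (6R,7S,8R,10R) | C=C1C(=O)O[C@@H](/C=C(/CO[Si](c2ccccc2)(c2ccccc2)C(C)(C)C)I)[C@@H]1[C@H](O)C[C@](C)(C#C)O[Si](CC)(CC)CC | intermediate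
18 | 8-O-(E)-but-2-enoate of 17 (6R,7S,8R,10R) | C=C1C(=O)O[C@@H](/C=C(/CO[Si](c2ccccc2)(c2ccccc2)C(C)(C)C)I)[C@@H]1[C@H](OC(=O)/C=C/C)C[C@](C)(C#C)O[Si](CC)(CC)CC | intermediate
19 | 13-(dimethylamino)-11,13-dihydro adduct of 18 (6R,7S,8R,10R,11S) | CN(C)C[C@H]1C(=O)O[C@@H](/C=C(/CO[Si](c2ccccc2)(c2ccccc2)C(C)(C)C)I)[C@@H]1[C@H](OC(=O)/C=C/C)C[C@](C)(C#C)O[Si](CC)(CC)CC | intermediate
20 | ten-membered ynone (C1≡C2–C3=O) fused to the masked lactone, 10-O-triethylsilyl (6S,7S,8R,10R,11S) | CN(C)C[C@H]1C(=O)O[C@H]2/C=C(/CO[Si](c3ccccc3)(c3ccccc3)C(C)(C)C)C(=O)C#C[C@](C)(O[Si](CC)(CC)CC)C[C@@H](OC(=O)/C=C/C)[C@H]12 | intermediate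
21 | enaminone from 20 (dimethylamino on C1, cis C1=C2 in the ring) | CN(C)C[C@H]1C(=O)O[C@H]2/C=C(/CO[Si](c3ccccc3)(c3ccccc3)C(C)(C)C)C(=O)/C=C(/N(C)C)[C@](C)(O[Si](CC)(CC)CC)C[C@@H](OC(=O)/C=C/C)[C@H]12 | intermediate
22 | 15-O-TBDPS-13-(dimethylamino)-11,13-dihydro derivative of the target (6S,7S,8R,10R,11S) | CN(C)C[C@H]1C(=O)O[C@H]2/C=C(/CO[Si](c4ccccc4)(c4ccccc4)C(C)(C)C)C3=CC(=O)[C@@](C)(C[C@@H](OC(=O)/C=C/C)[C@H]12)O3 | intermediate
23 | trimethylammonium iodide of 22 | C[N+](C)(C)C[C@H]1C(=O)O[C@H]2/C=C(/CO[Si](c4ccccc4)(c4ccccc4)C(C)(C)C)C3=CC(=O)[C@@](C)(C[C@@H](OC(=O)/C=C/C)[C@H]12)O3.[I-] | intermediate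
24 | 15-O-(tert-butyldiphenylsilyl) ether of the target (6S,7S,8R,10R) | C=C1C(=O)O[C@H]2/C=C(/CO[Si](c4ccccc4)(c4ccccc4)C(C)(C)C)C3=CC(=O)[C@@](C)(C[C@@H](OC(=O)/C=C/C)[C@H]12)O3 | intermediate
25 | CNP0225232.1 (6S,7S,8R,10R) | C=C1C(=O)O[C@H]2/C=C(/CO)C3=CC(=O)[C@@](C)(C[C@@H](OC(=O)/C=C/C)[C@H]12)O3 | target

## Step count and risks

Total steps: 16. Longest linear sequence: 11 (steps 1–5 or 6–10, then 11–16).

**Step 14 (Proposed new method).** The acylpalladium may be consumed by intermolecular coupling (oligomer formation), or the catalyst may stall before transmetalation, so that the ten-membered ring does not close. The fallback keeps the C2–C3 ring closure but makes it a Nozaki–Hiyama–Kishi addition. It sets out from 19 and returns at 20.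
- Stille coupling of 19 with (tributylstannyl)methanol (Pd(PPh3)4, toluene, 80 °C) gives the C3 allylic alcohol F1.
- MnO2 in CH2Cl2 gives the (Z)-enal F2.
- N-iodomorpholine hydroiodide in THF converts the terminal alkyne into the 1-iodoalkyne F3.
- CrCl2 with catalytic NiCl2 in THF/DMF at high dilution adds the alkynylchromium (trivalent chromium) to the aldehyde and closes the ring to the cyclic propargylic alcohol F4 (both C3 epimers are usable).
- MnO2 oxidizes F4 to ynone 20, which is carried through the amine and acid stages of step 14 to 22.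

**Step 11.** Loss of aldehyde-face control, for example reaction through an open transition state in the aqueous medium, would give mainly the C8 epimer. The fallback corrects C8 by inversion instead of by the allylation. It sets out from 10 and 16 and returns at 18: the 8-epi alcohol F5 is esterified under Mitsunobu conditions ((E)-but-2-enoic acid, PPh3, diisopropyl azodicarboxylate, THF, 0 °C), which installs the crotonate with inversion and gives 18 directly.

**Step 3.** β-Elimination of the siloxide from the vinylaluminate (allenol formation), or loss of regiocontrol between the two oxygenated alkyne termini, would erode the yield of the Z-iodide. The fallback replaces hydroalumination by hydrosilylation. It sets out from 5 and returns at 7: trans-hydrosilylation with Et3SiH and [Cp*Ru(MeCN)3]PF6 (CH2Cl2, 0 °C) places silicon on C4 and gives vinylsilane F6; iododesilylation with N-iodosuccinimide in (CF3)2CHOH at 0 °C then gives 7 with retention of geometry.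

## Further compounds

F1 | step 14 | C3 allylic alcohol from 19 (CH2OH in place of iodine on C4) | CN(C)C[C@H]1C(=O)O[C@@H](/C=C(/CO[Si](c2ccccc2)(c2ccccc2)C(C)(C)C)CO)[C@@H]1[C@H](OC(=O)/C=C/C)C[C@](C)(C#C)O[Si](CC)(CC)CC
F2 | step 14 | (Z)-enal (C3 aldehyde on C4) | CN(C)C[C@H]1C(=O)O[C@@H](/C=C(/CO[Si](c2ccccc2)(c2ccccc2)C(C)(C)C)C=O)[C@@H]1[C@H](OC(=O)/C=C/C)C[C@](C)(C#C)O[Si](CC)(CC)CC
F3 | step 14 | enal with 1-iodoalkyne at C2 | CN(C)C[C@H]1C(=O)O[C@@H](/C=C(/CO[Si](c2ccccc2)(c2ccccc2)C(C)(C)C)C=O)[C@@H]1[C@H](OC(=O)/C=C/C)C[C@](C)(C#CI)O[Si](CC)(CC)CC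
F4 | step 14 | ten-membered cyclic propargylic alcohol (C3 carbinol, epimer mixture) | CN(C)C[C@H]1C(=O)O[C@H]2/C=C(/CO[Si](c3ccccc3)(c3ccccc3)C(C)(C)C)C(O)C#C[C@](C)(O[Si](CC)(CC)CC)C[C@@H](OC(=O)/C=C/C)[C@H]12
F5 | step 11 | 8-epi alcohol of 17 (6R,7S,8S,10R) | C=C1C(=O)O[C@@H](/C=C(/CO[Si](c2ccccc2)(c2ccccc2)C(C)(C)C)I)[C@@H]1[C@@H](O)C[C@](C)(C#C)O[Si](CC)(CC)CC
F6 | step 3 | (3R,4Z)-6-[(tert-butyldiphenylsilyl)oxy]-5-(triethylsilyl)hexa-1,4-dien-3-ol | C=C[C@@H](O)/C=C(/CO[Si](c1ccccc1)(c1ccccc1)C(C)(C)C)[Si](CC)(CC)CC
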